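Everything rests on disconnecting C4a–C4, C4–C3 and C3''–C4'' at once (each half numbered as a flavanone: plain locants for the 7-hydroxy unit 1, double primes for the 5,7-dihydroxy unit 2). In the target, the bonded ring C carbons C3 and C3'' each hold a carbonyl carbon and have like configuration, which is what suprafacial addition of two carbonyl carbons to a trans C3=C3'' olefin produces. A carbonylative palladium cascade on an aryl iodide therefore builds ring C of unit 1 and both stereocentres in one operation. Its substrate is the (S,S)-configured (E)-1,4-diarylbut-2-ene-1,4-diyl bis(aryl ether): C2 carries the 2-iodo-5-benzyloxyphenyl ether, C2'' the 3,5-dibenzyloxyphenyl ether, and both rings B are pivalate-protected.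

Key step: step 8

Remarks on the chemistry
- Stereochemistry: the target is (2S,3R,2''S,3''R), 2,3-trans in both units, so the cascade substrate must be the (S,S)-bis(aryl ether), reached by two inversions from the (R,R)-diol.
- Substrate design: rings B carry pivalate esters, not alkyl ethers, because a 4-alkoxyphenyl group would make each benzylic, allylic C–O bond easy to ionise in the Mitsunobu steps, towards zerovalent palladium and in acid.
- End game: the methyl ester is cleaved without hydroxide, since base would open the flavanone ring or expel the C2'' aryloxide.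
- Assumption: in the oxazaborolidine reduction the aryl group acts as the larger ketone substituent (as in aryl alkyl ketones), so the (S)-catalyst should give the (R)-carbinols; if the sense is opposite, the (R)-catalyst is used with no other change.
- Assumption: 3-(benzyloxy)phenol and 3,5-bis(benzyloxy)phenol are purchased.

Step 1
Reactants: 1 fumaryl chloride
Product: 2 (E)-N1,N4-dimethoxy-N1,N4-dimethylbut-2-enediamide
Conditions: MeNHOMe·HCl (2.2 equiv), K2CO3, CH2Cl2/H2O, 0 °C
Reagents that add atoms: N,O-dimethylhydroxylamine hydrochloride, CNOC.Cl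
Why: Schotten–Baumann acylation of the hydroxylamine by the diacid chloride gives the bis-Weinreb amide and leaves the E alkene untouched.

Step 2
Reactants: 3 4-iodophenol
Product: 4 4-iodophenyl pivalate
Conditions: PivCl, Et3N, DMAP (cat.), CH2Cl2, 0 °C → rt
Reagents that add atoms: pivaloyl chloride, CC(C)(C)C(=O)Cl
Why: DMAP-catalysed esterification of the phenol installs a hindered, electron-withdrawing ester that tolerates the organomagnesium, borane, Mitsunobu and carbonylation steps.

Step 3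
Reactants: 4 4-iodophenyl pivalate; 2 (E)-N1,N4-dimethoxy-N1,N4-dimethylbut-2-enediamide
Product: 6 (E)-1,4-bis[4-(pivaloyloxy)phenyl]but-2-ene-1,4-dione, via arylmagnesium chloride 5 (not isolated)
Conditions: 4 (2.3 equiv), iPrMgCl·LiCl, THF, −20 °C; then 2, −20 → 0 °C; aq. NH4Cl
Reagents that add atoms: none
Why: Iodine–magnesium exchange at low temperature spares the hindered aryl ester, and the Weinreb ketone synthesis (two 1,2-additions through chelated tetrahedral intermediates) stops at the E enedione.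

Step 4
Reactants: 6 (E)-1,4-bis[4-(pivaloyloxy)phenyl]but-2-ene-1,4-dione
Product: 7 (1R,4R,2E)-1,4-bis[4-(pivaloyloxy)phenyl]but-2-ene-1,4-diol
Conditions: (S)-2-methyl-CBS-oxazaborolidine (0.4 equiv), BH3·SMe2, THF, −20 °C, slow addition of 6; MeOH; meso diol removed by chromatography
Reagents that add atoms: none
Why: Corey–Bakshi–Shibata reduction sets both carbinol centres under catalyst control, and since a wrong event at one centre ends in the separable meso diol, the C2-symmetric (R,R)-diol should be enriched by statistical amplification.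

Step 5
Reactants: 8 3-(benzyloxy)phenol
Product: 9 5-(benzyloxy)-2-iodophenol
Conditions: I2, NaHCO3, THF/H2O, 0 °C → rt; chromatography
Reagents that add atoms: iodine, II
Why: Electrophilic aromatic iodination of the phenol goes mainly to the open carbon ortho to OH and para to the benzyloxy group, as is known for 3-alkoxyphenols, and the para-iodo isomer is separable.

Step 6
Reactants: 7 (1R,4R,2E)-1,4-bis[4-(pivaloyloxy)phenyl]but-2-ene-1,4-diol; 10 3,5-bis(benzyloxy)phenol
Product: 11 (1R,4S,2E)-4-[3,5-bis(benzyloxy)phenoxy]-1,4-bis[4-(pivaloyloxy)phenyl]but-2-en-1-ol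
Conditions: 7 (2.5 equiv, excess recovered), PPh3, DIAD, toluene, −20 → 0 °C
Reagents that add atoms: none
Why: Mitsunobu etherification (SN2 with inversion) at one of the two homotopic hydroxyls gives the (S)-ether, with the excess diol limiting double etherification and the acyloxy rings B holding back ionisation of the alkoxyphosphonium ion.

Step 7
Reactants: 11 (1R,4S,2E)-4-[3,5-bis(benzyloxy)phenoxy]-1,4-bis[4-(pivaloyloxy)phenyl]but-2-en-1-ol; 9 5-(benzyloxy)-2-iodophenol
Product: 12 (1S,4S,2E)-1-[5-(benzyloxy)-2-iodophenoxy]-4-[3,5-bis(benzyloxy)phenoxy]-1,4-bis[4-(pivaloyloxy)phenyl]but-2-ene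
Conditions: 9 (1.5 equiv), PPh3, DIAD, toluene, 0 °C → rt
Reagents that add atoms: none
Why: A second Mitsunobu etherification inverts the remaining (R)-carbinol with the acidic ortho-iodophenol and completes the (S,S)-bis(aryl ether) with two different rings A.

Step 8
Reactants: 12 (1S,4S,2E)-1-[5-(benzyloxy)-2-iodophenoxy]-4-[3,5-bis(benzyloxy)phenoxy]-1,4-bis[4-(pivaloyloxy)phenyl]but-2-ene
Product: 13 methyl (2R,3S)-2-[(2S,3R)-7-(benzyloxy)-4-oxo-2-[4-(pivaloyloxy)phenyl]chroman-3-yl]-3-[3,5-bis(benzyloxy)phenoxy]-3-[4-(pivaloyloxy)phenyl]propanoate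
Conditions: Pd(OAc)2 (10 mol %), PPh3 (40 mol %), CO (40 atm), MeOH (4 equiv), iPr2NEt (3 equiv), MeCN–toluene 1:1, 80 °C
Reagents that add atoms: carbon monoxide, [C-]#[O+] (two molecules); methanol, CO
Why: Proposed new method: zerovalent palladium (formed in situ from Pd(OAc)2, PPh3 and CO) inserts into the C4a–I bond, CO insertion gives the aroylpalladium iodide, this adds syn across the E C3=C3'' bond (C4–C3 formed, palladium on C3''), and a second CO insertion with retention followed by methanolysis makes C3''–C4'' as the ester and frees zerovalent palladium. The closest known reaction type is cyclic acylpalladation of alkenes tethered to ortho-iodoarenes ended by carbonylative esterification, known for terminal and 1,1-disubstituted alkenes but not for a 1,2-disubstituted alkene flanked by two allylic aryl ethers and bearing β-hydrogens. Ring C of unit 1 closes in the 6-exo-trig mode. C3 is set by the chair-like insertion geometry in which the C2 aryl group sits equatorial, so C4 enters the alkene face anti to that aryl group (2,3-trans), and C3'' is set by the syn course of migratory insertion on the E alkene together with retentive carbonylation, which gives the like C3/C3'' pair. The step needs alkene insertion to outrun methanolysis of the aroylpalladium species and carbonylation of the C3''–palladium bond to outrun loss of β-hydrogen or β-aryloxide, for which the 6-exo tether, the low methanol charge, 40 atm of CO and chelation of palladium by the new C4 ketone are relied on, while the ester-bearing rings B disfavour ionisation of the allylic C–O bonds by zerovalent palladium. Any 2,3-cis material should be correctable, since C3 and C3'' both end up α to a ketone and the trans arrangement is the more stable one.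

Step 9
Reactants: 13 methyl (2R,3S)-2-[(2S,3R)-7-(benzyloxy)-4-oxo-2-[4-(pivaloyloxy)phenyl]chroman-3-yl]-3-[3,5-bis(benzyloxy)phenoxy]-3-[4-(pivaloyloxy)phenyl]propanoate
Product: 15 (2R,3S)-2-[(2S,3R)-7-(benzyloxy)-4-oxo-2-[4-(pivaloyloxy)phenyl]chroman-3-yl]-3-[3,5-bis(benzyloxy)phenoxy]-3-[4-(pivaloyloxy)phenyl]propanoic acid, via trimethylstannyl ester 14 (not isolated)
Conditions: Me3SnOH (6 equiv), 1,2-dichloroethane, 80 °C; 5% aq. HCl wash
Reagents that add atoms: trimethyltin hydroxide, C[Sn](C)(C)O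
Why: Trimethyltin hydroxide hydrolysis cleaves the methyl ester under neutral conditions, so neither retro-oxa-Michael opening of the flavanone nor β-elimination of the C2'' aryloxide is triggered and no stereocentre is touched.

Step 10
Reactants: 15 (2R,3S)-2-[(2S,3R)-7-(benzyloxy)-4-oxo-2-[4-(pivaloyloxy)phenyl]chroman-3-yl]-3-[3,5-bis(benzyloxy)phenoxy]-3-[4-(pivaloyloxy)phenyl]propanoic acid
Product: 17 (2S,3R,2''S,3''R)-7,5'',7''-tris(benzyloxy)-2,2''-bis[4-(pivaloyloxy)phenyl]-3,3''-bichromane-4,4''-dione, via mixed trifluoroacetic anhydride 16 (not isolated)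
Conditions: (CF3CO)2O (3 equiv), CH2Cl2, 0 °C → rt; aq. NaHCO3
Reagents that add atoms: none
Why: Intramolecular Friedel–Crafts acylation through the mixed anhydride attacks either equivalent ortho carbon of the strongly activated 3,5-dibenzyloxyphenyl ether and closes ring C of unit 2 with the existing C2''/C3'' centres carried over.

Step 11
Reactants: 17 (2S,3R,2''S,3''R)-7,5'',7''-tris(benzyloxy)-2,2''-bis[4-(pivaloyloxy)phenyl]-3,3''-bichromane-4,4''-dione
Product: 18 (2S,3R,2''S,3''R)-7,5'',7''-tris(benzyloxy)-2,2''-bis(4-hydroxyphenyl)-3,3''-bichromane-4,4''-dione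
Conditions: HCl (3 M in MeOH), 1,4-dioxane, 50 °C
Reagents that add atoms: none
Why: Acid-catalysed transesterification with methanol removes the two aryl pivalates without base, so the flavanone rings cannot open and acid enolisation can only favour the 2,3-trans arrangement already present.

Step 12
Reactants: 18 (2S,3R,2''S,3''R)-7,5'',7''-tris(benzyloxy)-2,2''-bis(4-hydroxyphenyl)-3,3''-bichromane-4,4''-dione
Product: 19 (2S,3R,2''S,3''R)-7,5'',7''-trihydroxy-2,2''-bis(4-hydroxyphenyl)-3,3''-bichromane-4,4''-dione (target)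
Conditions: H2 (1 atm), 10% Pd/C, EtOAc/MeOH, rt
Reagents that add atoms: none
Why: Hydrogenolysis of the three aryl benzyl ethers over Pd/C under neutral conditions frees the remaining phenols and leaves the ketones and the ring C ethers intact.

Compound list
1 | fumaryl chloride | O=C(Cl)/C=C/C(=O)Cl | starting material
2 | (E)-N1,N4-dimethoxy-N1,N4-dimethylbut-2-enediamide | CON(C)C(=O)/C=C/C(=O)N(C)OC | intermediate
3 | 4-iodophenol | Oc1ccc(I)cc1 | starting material
4 | 4-iodophenyl pivalate | CC(C)(C)C(=O)Oc1ccc(I)cc1 | intermediate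
5 | [4-(pivaloyloxy)phenyl]magnesium chloride (LiCl complex) | CC(C)(C)C(=O)Oc1ccc([Mg]Cl)cc1 | intermediate (not isolated)
6 | (E)-1,4-bis[4-(pivaloyloxy)phenyl]but-2-ene-1,4-dione | CC(C)(C)C(=O)Oc1ccc(cc1)C(=O)/C=C/C(=O)c1ccc(OC(=O)C(C)(C)C)cc1 | intermediate
7 | (1R,4R,2E)-1,4-bis[4-(pivaloyloxy)phenyl]but-2-ene-1,4-diol | CC(C)(C)C(=O)Oc1ccc(cc1)[C@H](O)/C=C/[C@@H](O)c1ccc(OC(=O)C(C)(C)C)cc1 | intermediate
8 | 3-(benzyloxy)phenol | Oc1cccc(OCc2ccccc2)c1 | starting material
9 | 5-(benzyloxy)-2-iodophenol | Oc1cc(OCc2ccccc2)ccc1I | intermediate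
10 | 3,5-bis(benzyloxy)phenol | Oc1cc(OCc2ccccc2)cc(OCc2ccccc2)c1 | starting material
11 | (1R,4S,2E)-4-[3,5-bis(benzyloxy)phenoxy]-1,4-bis[4-(pivaloyloxy)phenyl]but-2-en-1-ol | O[C@@H](c1ccc(OC(=O)C(C)(C)C)cc1)/C=C/[C@H](Oc1cc(OCc2ccccc2)cc(OCc2ccccc2)c1)c1ccc(OC(=O)C(C)(C)C)cc1 | intermediate
12 | (1S,4S,2E)-1-[5-(benzyloxy)-2-iodophenoxy]-4-[3,5-bis(benzyloxy)phenoxy]-1,4-bis[4-(pivaloyloxy)phenyl]but-2-ene | Ic1ccc(OCc2ccccc2)cc1O[C@H](c1ccc(OC(=O)C(C)(C)C)cc1)/C=C/[C@H](Oc1cc(OCc2ccccc2)cc(OCc2ccccc2)c1)c1ccc(OC(=O)C(C)(C)C)cc1 | intermediate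
13 | methyl (2R,3S)-2-[(2S,3R)-7-(benzyloxy)-4-oxo-2-[4-(pivaloyloxy)phenyl]chroman-3-yl]-3-[3,5-bis(benzyloxy)phenoxy]-3-[4-(pivaloyloxy)phenyl]propanoate | O=C1c2ccc(OCc3ccccc3)cc2O[C@H](c2ccc(OC(=O)C(C)(C)C)cc2)[C@H]1[C@@H](C(=O)OC)[C@H](Oc1cc(OCc2ccccc2)cc(OCc2ccccc2)c1)c1ccc(OC(=O)C(C)(C)C)cc1 | intermediate
14 | trimethylstannyl ester of acid 15 | O=C1c2ccc(OCc3ccccc3)cc2O[C@H](c2ccc(OC(=O)C(C)(C)C)cc2)[C@H]1[C@@H](C(=O)O[Sn](C)(C)C)[C@H](Oc1cc(OCc2ccccc2)cc(OCc2ccccc2)c1)c1ccc(OC(=O)C(C)(C)C)cc1 | intermediate (not isolated)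
15 | (2R,3S)-2-[(2S,3R)-7-(benzyloxy)-4-oxo-2-[4-(pivaloyloxy)phenyl]chroman-3-yl]-3-[3,5-bis(benzyloxy)phenoxy]-3-[4-(pivaloyloxy)phenyl]propanoic acid | O=C1c2ccc(OCc3ccccc3)cc2O[C@H](c2ccc(OC(=O)C(C)(C)C)cc2)[C@H]1[C@@H](C(=O)O)[C@H](Oc1cc(OCc2ccccc2)cc(OCc2ccccc2)c1)c1ccc(OC(=O)C(C)(C)C)cc1 | intermediate
16 | mixed anhydride of acid 15 and trifluoroacetic acid | O=C1c2ccc(OCc3ccccc3)cc2O[C@H](c2ccc(OC(=O)C(C)(C)C)cc2)[C@H]1[C@@H](C(=O)OC(=O)C(F)(F)F)[C@H](Oc1cc(OCc2ccccc2)cc(OCc2ccccc2)c1)c1ccc(OC(=O)C(C)(C)C)cc1 | intermediate (not isolated)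
17 | (2S,3R,2''S,3''R)-7,5'',7''-tris(benzyloxy)-2,2''-bis[4-(pivaloyloxy)phenyl]-3,3''-bichromane-4,4''-dione | O=C1c2ccc(OCc3ccccc3)cc2O[C@H](c2ccc(OC(=O)C(C)(C)C)cc2)[C@H]1[C@H]1C(=O)c2c(OCc3ccccc3)cc(OCc3ccccc3)cc2O[C@@H]1c1ccc(OC(=O)C(C)(C)C)cc1 | intermediate
18 | (2S,3R,2''S,3''R)-7,5'',7''-tris(benzyloxy)-2,2''-bis(4-hydroxyphenyl)-3,3''-bichromane-4,4''-dione | O=C1c2ccc(OCc3ccccc3)cc2O[C@H](c2ccc(O)cc2)[C@H]1[C@H]1C(=O)c2c(OCc3ccccc3)cc(OCc3ccccc3)cc2O[C@@H]1c1ccc(O)cc1 | intermediate
19 | (2S,3R,2''S,3''R)-7,5'',7''-trihydroxy-2,2''-bis(4-hydroxyphenyl)-3,3''-bichromane-4,4''-dione | O=C1c2ccc(O)cc2O[C@H](c2ccc(O)cc2)[C@H]1[C@H]1C(=O)c2c(O)cc(O)cc2O[C@@H]1c1ccc(O)cc1 | target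

Total step count: 12. Longest linear sequence: 10 steps (1, 3, 4, 6, 7, 8, 9, 10, 11, 12).

Steps most likely to fail

1. Step 8 (new method). The aroylpalladium species may be esterified by methanol before it adds to the hindered alkene. The C3''–palladium intermediate may lose β-hydrogen or β-aryloxide before it is carbonylated. Zerovalent palladium may ionise an allylic aryl ether, or the alkene may be entered from the wrong face. Fallback with known chemistry, setting out from 11: Mitsunobu etherification of 11 with 3-(benzyloxy)phenol 8 (PPh3, DIAD, toluene) gives the iodine-free (1S,4S)-bis(aryl ether) F1. Oxidative bis(methoxycarbonylation) of its alkene (PdCl2 as catalyst kept divalent by CuCl2, NaOAc, CO 3 atm, MeOH, rt) is a syn addition of two ester carbons known for 1,2-disubstituted alkenes. It should give the (2R,3R)-succinate diester F2 with the like C3/C3'' pair; facial selectivity is not assured, so F2 is separated by chromatography. Me3SnOH (1,2-dichloroethane, 80 °C) then gives the (2R,3R)-diacid F3. Twofold Friedel–Crafts acylation (trifluoroacetic anhydride, catalytic TfOH, CH2Cl2) closes ring C of both units, the resorcinol-derived ring reacting para to its benzyloxy group. The route is rejoined at 17.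

2. Step 6. The alkoxyphosphonium intermediate may ionise, which would erode configuration or let the phenol enter at C3 (SN2′), and both hydroxyls may be etherified. Fallback, setting out from 7: mono-oxidation with MnO2 (CH2Cl2, rt) gives the (R)-hydroxy enone F4; over-oxidised material is dione 6 and returns to step 4. Mitsunobu etherification of F4 with phenol 10 gives the (S)-aryloxy enone F5 with inversion, the conjugated carbonyl opposing ionisation and removing the SN2′ pathway. Reduction of F5 with the (S)-oxazaborolidine and BH3·SMe2 of step 4 gives the (R)-carbinol. The route is rejoined at 11.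

3. Step 9. Attack at the hindered ester carbonyl may be slow, and forcing it may start to cleave the aryl pivalates. Fallback, setting out from 13: LiI in ethyl acetate at reflux cleaves the O–CH3 bond by SN2 attack of iodide at the methyl group, which is insensitive to crowding at the acyl carbon and spares aryl esters. This gives the lithium carboxylate F6, and dilute HCl then gives the acid. The route is rejoined at 15.

Further compounds
F1 | step 8 | (1S,4S,2E)-1-[3-(benzyloxy)phenoxy]-4-[3,5-bis(benzyloxy)phenoxy]-1,4-bis[4-(pivaloyloxy)phenyl]but-2-ene | O(Cc1ccccc1)c1cccc(O[C@H](c2ccc(OC(=O)C(C)(C)C)cc2)/C=C/[C@H](Oc2cc(OCc3ccccc3)cc(OCc3ccccc3)c2)c2ccc(OC(=O)C(C)(C)C)cc2)c1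
F2 | step 8 | dimethyl (2R,3R)-2-{(S)-[3-(benzyloxy)phenoxy][4-(pivaloyloxy)phenyl]methyl}-3-{(S)-[3,5-bis(benzyloxy)phenoxy][4-(pivaloyloxy)phenyl]methyl}butanedioate | COC(=O)[C@@H]([C@H](Oc1cccc(OCc2ccccc2)c1)c1ccc(OC(=O)C(C)(C)C)cc1)[C@@H](C(=O)OC)[C@H](Oc1cc(OCc2ccccc2)cc(OCc2ccccc2)c1)c1ccc(OC(=O)C(C)(C)C)cc1
F3 | step 8 | (2R,3R)-2-{(S)-[3-(benzyloxy)phenoxy][4-(pivaloyloxy)phenyl]methyl}-3-{(S)-[3,5-bis(benzyloxy)phenoxy][4-(pivaloyloxy)phenyl]methyl}butanedioic acid | OC(=O)[C@@H]([C@H](Oc1cccc(OCc2ccccc2)c1)c1ccc(OC(=O)C(C)(C)C)cc1)[C@@H](C(=O)O)[C@H](Oc1cc(OCc2ccccc2)cc(OCc2ccccc2)c1)c1ccc(OC(=O)C(C)(C)C)cc1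
F4 | step 6 | (4R,2E)-4-hydroxy-1,4-bis[4-(pivaloyloxy)phenyl]but-2-en-1-one | O=C(/C=C/[C@@H](O)c1ccc(OC(=O)C(C)(C)C)cc1)c1ccc(OC(=O)C(C)(C)C)cc1
F5 | step 6 | (4S,2E)-4-[3,5-bis(benzyloxy)phenoxy]-1,4-bis[4-(pivaloyloxy)phenyl]but-2-en-1-one | O=C(/C=C/[C@H](Oc1cc(OCc2ccccc2)cc(OCc2ccccc2)c1)c1ccc(OC(=O)C(C)(C)C)cc1)c1ccc(OC(=O)C(C)(C)C)cc1
F6 | step 9 | lithium carboxylate of acid 15 | O=C1c2ccc(OCc3ccccc3)cc2O[C@H](c2ccc(OC(=O)C(C)(C)C)cc2)[C@H]1[C@@H](C(=O)[O-])[C@H](Oc1cc(OCc2ccccc2)cc(OCc2ccccc2)c1)c1ccc(OC(=O)C(C)(C)C)cc1.[Li+]
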